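Ring labels: A = 4-hydroxy-3-methoxyphenyl; B = the arene with OH and OMe on either side of the bridging CH2 (its C1 carries the ethylene bridge, its C4 the bridging CH2); C = the arene whose OH lies para to the bridging CH2 (C1 carries that CH2); D = 3-hydroxyphenyl.
Cuts: (a) the bond from the bridging carbon to C4 of ring B; (b) inside ring C the bond C1-C2, followed by two C-C bonds of the opened tetraketide chain; (c) the bond from C1 of ring B to the CH2 of the A/B ethylene bridge.
Enabling feature: ring C has oxygen only on C4 and C6 (alternate carbons), the ring D ethyl chain on C2 and a one-carbon substituent on C1. This is the pattern of a 6-alkyl-2,4-dihydroxybenzoate, so ring C is the folded form of a 3,5,7-triketo acid whose carboxyl carbon ends up as the bridging CH2.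
Forward: rings A, B and D are bought as arenes. The triketo acid is assembled on trimethyldioxinone (acetyl unit, then the ring D propanoyl unit) and folded to ring C, the only ring that is built. A and B are joined by a B-alkyl Suzuki-Miyaura coupling, lithiated ring B opens the benzodioxinone, and the ketone is taken down to CH2 before deprotection.
Stereochemistry: the target has no stereocentre and no stereogenic double bond. The centres that appear on the way (cyclic aldol, diaryl carbinol) are racemic and are erased again.
Key step: step 6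

Assumption: the SMILES carries no stereodescriptor and the structure has no stereogenic element, so the target is treated as achiral and no step is asked to be stereoselective.

Step 1
Reactants: 1 3-hydroxybenzaldehyde
Product: 2 3-(benzyloxy)benzaldehyde
Conditions: BnBr (1.1 equiv), K2CO3, DMF, rt
Reagents that add atoms: benzyl bromide, BrCc1ccccc1
Why: Williamson ether synthesis on the phenoxide leaves the non-enolisable aldehyde untouched, and benzyl is chosen because it withstands the bases, hydrides and brief acid used later and leaves by hydrogenolysis in the last step.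

Step 2
Reactants: 2 3-(benzyloxy)benzaldehyde; 3 Meldrum's acid (2,2-dimethyl-1,3-dioxane-4,6-dione)
Product: 6 3-[3-(benzyloxy)phenyl]propanoic acid, via benzylidene Meldrum's acid 4 (not isolated), via benzyl Meldrum's acid 5 (not isolated)
Conditions: HCO2H/Et3N (5:2), rt, then 100 °C
Reagents that add atoms: none
Why: Knoevenagel condensation gives 4, formate transfers hydride to this strong Michael acceptor to give 5, and at 100 °C the dioxanedione is hydrolysed by the water of condensation and decarboxylates, a metal-free reductive sequence that cannot cleave the benzyl ether.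

Step 3
Reactants: 6 3-[3-(benzyloxy)phenyl]propanoic acid
Product: 8 3-[3-(benzyloxy)phenyl]-N-methoxy-N-methylpropanamide, via acyl imidazole 7 (not isolated)
Conditions: 1,1'-carbonyldiimidazole, CH2Cl2, rt; then MeNH(OMe)·HCl, rt
Reagents that add atoms: N,O-dimethylhydroxylamine hydrochloride, CNOC.Cl
Why: Carbonyldiimidazole activation followed by aminolysis is the standard Weinreb amide synthesis and provides an acyl donor that accepts a carbanion only once.

Step 4
Reactants: 9 2,2,6-trimethyl-4H-1,3-dioxin-4-one; 10 acetyl chloride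
Product: 12 2,2-dimethyl-6-(2-oxopropyl)-4H-1,3-dioxin-4-one, via lithium dienolate 11 (not isolated)
Conditions: LiN(SiMe3)2, THF, -78 °C; then 10 (0.5 equiv relative to 11), -78 to -20 °C; 1 M HCl
Reagents that add atoms: none
Why: Kinetic deprotonation of the C6 methyl group gives cross-conjugated dienolate 11, which undergoes the known gamma-selective C-acylation (vinylogous Claisen-type acylation), the surplus enolate absorbing the acidic proton of the product.

Step 5
Reactants: 12 2,2-dimethyl-6-(2-oxopropyl)-4H-1,3-dioxin-4-one; 8 3-[3-(benzyloxy)phenyl]-N-methoxy-N-methylpropanamide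
Product: 14 6-{6-[3-(benzyloxy)phenyl]-2,4-dioxohexyl}-2,2-dimethyl-4H-1,3-dioxin-4-one, via dilithio dianion 13 (not isolated)
Conditions: LiN(iPr)2 (2.2 equiv), THF, -78 to -40 °C; then 8, -78 to -20 °C; 1 M HCl quench; used without long storage
Reagents that add atoms: none
Why: Double deprotonation gives dianion 13, which reacts at its last-formed and most nucleophilic terminal carbon (Claisen-type acylation of a 1,3-dicarbonyl dianion), and the N-methoxy-N-methyl group holds the adduct until the quench, so neither over-addition nor proton transfer from the more acidic product should interfere.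

Step 6
Reactants: 14 6-{6-[3-(benzyloxy)phenyl]-2,4-dioxohexyl}-2,2-dimethyl-4H-1,3-dioxin-4-one
Product: 16 5-{2-[3-(benzyloxy)phenyl]ethyl}-7-hydroxy-2,2-dimethyl-4H-1,3-benzodioxin-4-one, via cyclic aldol 15 (not isolated)
Conditions: Et3N (5 equiv), CH2Cl2, rt
Reagents that add atoms: none
Why: Et3N removes a proton from the CH2 between dioxinone C6 and the first ketone, giving an extended dienolate whose alpha carbon (dioxinone C5) adds to the terminal, arylethyl-bearing ketone to form cyclic aldol 15; loss of water and enolisation of the remaining ring ketone then deliver the arene, so aromatisation makes the sequence irreversible. The closest known reaction type is the base-mediated aldol aromatisation of diketo-dioxinones to resorcylate acetonides, the laboratory version of the orsellinate fold of a tetraketide. The one new ring (ring C) closes in a 6-(enolexo)-exo-trig mode through the bond C4a-C5 of the benzodioxinone, which is C1-C2 of ring C. No stereocentre has to be controlled, since the two centres of 15 vanish on dehydration. The step needs mode selectivity against Claisen closure of the inter-ketone CH2 onto the lactone carbonyl, against O-cyclisation to a pyranone and against thermal loss of acetone to an acylketene; the lactone carbonyl is deactivated as a vinylogous carbonate, and a non-nucleophilic amine at room temperature neither opens nor cracks the dioxinone, so the six-membered aldol path with its irreversible dehydration should prevail. Because the C8a oxygen remains part of the acetonide and only the C7 hydroxyl is liberated, the two ring C oxygens leave this step chemically distinct, and steps 7 and 13 can address them one at a time.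

Step 7
Reactants: 16 5-{2-[3-(benzyloxy)phenyl]ethyl}-7-hydroxy-2,2-dimethyl-4H-1,3-benzodioxin-4-one
Product: 17 7-(benzyloxy)-5-{2-[3-(benzyloxy)phenyl]ethyl}-2,2-dimethyl-4H-1,3-benzodioxin-4-one
Conditions: BnBr, K2CO3, DMF, rt
Reagents that add atoms: benzyl bromide, BrCc1ccccc1
Why: Williamson etherification of the only free phenol marks the C7 oxygen as the future ring C hydroxyl, and carbonate in an aprotic solvent should not open the dioxinone.

Step 8
Reactants: 18 vanillin
Product: 19 4-(benzyloxy)-3-methoxybenzaldehyde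
Conditions: BnBr, K2CO3, DMF, rt
Reagents that add atoms: benzyl bromide, BrCc1ccccc1
Why: Williamson ether synthesis on the acidic para-formyl phenol is routine and gives a ring A protecting group that is only a weak director of lithiation.

Step 9
Reactants: 19 4-(benzyloxy)-3-methoxybenzaldehyde
Product: 20 1-(benzyloxy)-4-ethenyl-2-methoxybenzene
Conditions: Ph3PCH3Br, KOtBu, THF, 0 °C to rt
Reagents that add atoms: methyltriphenylphosphonium bromide, C[P+](c1ccccc1)(c1ccccc1)c1ccccc1.[Br-]
Why: Wittig methylenation of a non-enolisable aromatic aldehyde reliably gives the styrene and supplies the second carbon of the A/B bridge.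

Step 10
Reactants: 21 3-bromo-5-methoxyphenol
Product: 22 1-bromo-3-methoxy-5-(methoxymethoxy)benzene
Conditions: NaH, MOMCl, DMF, 0 °C
Reagents that add atoms: chloromethyl methyl ether, COCCl
Why: O-alkylation of the sodium phenoxide (Williamson type) installs the MOM acetal, chosen for ring B alone because it is a strong ortho-directing group for step 12.

Step 11
Reactants: 20 1-(benzyloxy)-4-ethenyl-2-methoxybenzene; 22 1-bromo-3-methoxy-5-(methoxymethoxy)benzene
Product: 24 1-(benzyloxy)-2-methoxy-4-{2-[3-methoxy-5-(methoxymethoxy)phenyl]ethyl}benzene, via B-alkyl-9-BBN borane 23 (not isolated)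
Conditions: 9-BBN-H, THF, 0 °C to rt; then 22, PdCl2(dppf) (3 mol %), 3 M aq NaOH, THF, 65 °C
Reagents that add atoms: none
Why: Anti-Markovnikov hydroboration with the bulky borane puts boron on the terminal carbon, and the B-alkyl Suzuki-Miyaura coupling forms the sp3-sp2 bond of the bibenzyl without any hydrogenation, so the benzyl ether is kept.

Step 12
Reactants: 24 1-(benzyloxy)-2-methoxy-4-{2-[3-methoxy-5-(methoxymethoxy)phenyl]ethyl}benzene; 17 7-(benzyloxy)-5-{2-[3-(benzyloxy)phenyl]ethyl}-2,2-dimethyl-4H-1,3-benzodioxin-4-one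
Product: 26 [4-(benzyloxy)-2-{2-[3-(benzyloxy)phenyl]ethyl}-6-hydroxyphenyl][4-{2-[4-(benzyloxy)-3-methoxyphenyl]ethyl}-2-methoxy-6-(methoxymethoxy)phenyl]methanone, via aryllithium 25 (not isolated)
Conditions: 24 (2.1 equiv), n-BuLi (2.0 equiv), THF, 0 °C; then 17 (1 equiv), -78 to 0 °C; aq NH4Cl; surplus 24 recovered
Reagents that add atoms: none
Why: Directed ortho-metalation removes the ring B proton flanked by OMe and OMOM (cooperating directors), and 25 then carries out a nucleophilic acyl substitution on the ring-constrained lactone carbonyl, whose adduct collapses with loss of acetone to a phenoxide-bearing ketone too electron-rich and hindered for a second addition, the extra equivalent of 25 covering what the liberated acetone consumes.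

Step 13
Reactants: 26 the hydroxybenzophenone of step 12
Product: 27 [4-(benzyloxy)-2-{2-[3-(benzyloxy)phenyl]ethyl}-6-methoxyphenyl][4-{2-[4-(benzyloxy)-3-methoxyphenyl]ethyl}-2-methoxy-6-(methoxymethoxy)phenyl]methanone
Conditions: MeI, K2CO3, DMF, 40 °C
Reagents that add atoms: iodomethane, CI
Why: Williamson methylation of the single free, hydrogen-bonded phenol set free from the acetonide fixes the ring C methoxy group.

Step 14
Reactants: 27 the methoxybenzophenone of step 13
Product: 28 rac-[4-(benzyloxy)-2-{2-[3-(benzyloxy)phenyl]ethyl}-6-methoxyphenyl][4-{2-[4-(benzyloxy)-3-methoxyphenyl]ethyl}-2-methoxy-6-(methoxymethoxy)phenyl]methanol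
Conditions: LiAlH4, THF, 0 °C to reflux; aqueous NaOH work-up
Reagents that add atoms: none
Why: Hydride reduction with the small and powerful LiAlH4 should overcome the four ortho substituents, the new carbinol centre forms as a racemate without any control, and it is erased in the next step.

Step 15
Reactants: 28 the diaryl carbinol of step 14
Product: 30 2-{[4-(benzyloxy)-2-{2-[3-(benzyloxy)phenyl]ethyl}-6-methoxyphenyl]methyl}-5-{2-[4-(benzyloxy)-3-methoxyphenyl]ethyl}-3-methoxyphenol, via MOM-bearing diarylmethane 29 (not isolated)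
Conditions: Et3SiH (6 equiv), TFA/CH2Cl2 (1:4), 0 °C to rt; aq NaHCO3
Reagents that add atoms: none
Why: In this ionic hydrogenation TFA ionises the doubly benzylic alcohol to a cation stabilised by four ortho or para oxygen donors, Et3SiH transfers hydride to give 29, and continued exposure cleaves the MOM acetal while the silane reduces the methoxymethyl cation, the plain benzyl ethers being far slower to ionise.

Step 16
Reactants: 30 the tribenzyl ether of step 15
Product: 31 4-{2-[3-hydroxy-4-({4-hydroxy-2-[2-(3-hydroxyphenyl)ethyl]-6-methoxyphenyl}methyl)-5-methoxyphenyl]ethyl}-2-methoxyphenol (CNP0078999.0)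
Conditions: H2 (1 atm), 10 % Pd/C, EtOAc/MeOH, rt
Reagents that add atoms: none
Why: Catalytic hydrogenolysis removes the three aryl benzyl ethers at once under neutral conditions, to which the methyl ethers, the bibenzyl bridges and the diarylmethane are inert.

Compound list
1 | 3-hydroxybenzaldehyde | O=Cc1cccc(O)c1 | starting material
2 | 3-(benzyloxy)benzaldehyde | O=Cc1cccc(OCc2ccccc2)c1 | intermediate
3 | Meldrum's acid (2,2-dimethyl-1,3-dioxane-4,6-dione) | CC1(C)OC(=O)CC(=O)O1 | starting material
4 | 5-[3-(benzyloxy)benzylidene]-2,2-dimethyl-1,3-dioxane-4,6-dione (not isolated) | CC1(C)OC(=O)C(=Cc2cccc(OCc3ccccc3)c2)C(=O)O1 | intermediate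
5 | 5-[3-(benzyloxy)benzyl]-2,2-dimethyl-1,3-dioxane-4,6-dione (not isolated) | CC1(C)OC(=O)C(Cc2cccc(OCc3ccccc3)c2)C(=O)O1 | intermediate
6 | 3-[3-(benzyloxy)phenyl]propanoic acid | OC(=O)CCc1cccc(OCc2ccccc2)c1 | intermediate
7 | 1-{3-[3-(benzyloxy)phenyl]propanoyl}imidazole (not isolated) | O=C(CCc1cccc(OCc2ccccc2)c1)n1ccnc1 | intermediate
8 | 3-[3-(benzyloxy)phenyl]-N-methoxy-N-methylpropanamide | CON(C)C(=O)CCc1cccc(OCc2ccccc2)c1 | intermediate
9 | 2,2,6-trimethyl-4H-1,3-dioxin-4-one | CC1=CC(=O)OC(C)(C)O1 | starting material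
10 | acetyl chloride | CC(=O)Cl | starting material
11 | lithium 2,2-dimethyl-6-methylidene-6H-1,3-dioxin-4-olate (not isolated) | [Li+].[O-]C1=CC(=C)OC(C)(C)O1 | intermediate
12 | 2,2-dimethyl-6-(2-oxopropyl)-4H-1,3-dioxin-4-one | CC(=O)CC1=CC(=O)OC(C)(C)O1 | intermediate
13 | dilithium dianion of 12, drawn as the bis-enolate (not isolated) | [Li+].[Li+].[O-]C1=CC(=CC(=C)[O-])OC(C)(C)O1 | intermediate
14 | 6-{6-[3-(benzyloxy)phenyl]-2,4-dioxohexyl}-2,2-dimethyl-4H-1,3-dioxin-4-one (drawn as the keto form, largely enolised) | CC1(C)OC(=O)C=C(CC(=O)CC(=O)CCc2cccc(OCc3ccccc3)c2)O1 | intermediate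
15 | 5-{2-[3-(benzyloxy)phenyl]ethyl}-5-hydroxy-2,2-dimethyl-4a,5-dihydro-4H-1,3-benzodioxine-4,7(6H)-dione, mixture of racemic diastereomers (not isolated) | CC1(C)OC(=O)C2C(O)(CCc3cccc(OCc4ccccc4)c3)CC(=O)C=C2O1 | intermediate
16 | 5-{2-[3-(benzyloxy)phenyl]ethyl}-7-hydroxy-2,2-dimethyl-4H-1,3-benzodioxin-4-one | CC1(C)OC(=O)c2c(CCc3cccc(OCc4ccccc4)c3)cc(O)cc2O1 | intermediate
17 | 7-(benzyloxy)-5-{2-[3-(benzyloxy)phenyl]ethyl}-2,2-dimethyl-4H-1,3-benzodioxin-4-one | CC1(C)OC(=O)c2c(CCc3cccc(OCc4ccccc4)c3)cc(OCc3ccccc3)cc2O1 | intermediate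
18 | vanillin | COc1cc(C=O)ccc1O | starting material
19 | 4-(benzyloxy)-3-methoxybenzaldehyde | COc1cc(C=O)ccc1OCc1ccccc1 | intermediate
20 | 1-(benzyloxy)-4-ethenyl-2-methoxybenzene | COc1cc(C=C)ccc1OCc1ccccc1 | intermediate
21 | 3-bromo-5-methoxyphenol | COc1cc(O)cc(Br)c1 | starting material
22 | 1-bromo-3-methoxy-5-(methoxymethoxy)benzene | COCOc1cc(Br)cc(OC)c1 | intermediate
23 | 9-{2-[4-(benzyloxy)-3-methoxyphenyl]ethyl}-9-borabicyclo[3.3.1]nonane (not isolated) | COc1cc(CCB2C3CCCC2CCC3)ccc1OCc1ccccc1 | intermediate
24 | 1-(benzyloxy)-2-methoxy-4-{2-[3-methoxy-5-(methoxymethoxy)phenyl]ethyl}benzene (rings A and B) | COCOc1cc(CCc2ccc(OCc3ccccc3)c(OC)c2)cc(OC)c1 | intermediate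
25 | 4-{2-[4-(benzyloxy)-3-methoxyphenyl]ethyl}-2-methoxy-6-(methoxymethoxy)phenyllithium (not isolated) | [Li]c1c(OC)cc(CCc2ccc(OCc3ccccc3)c(OC)c2)cc1OCOC | intermediate
26 | hydroxybenzophenone: ring C with 6-OH, 4-OBn and the ring D ethyl chain; ring B with OMe and OMOM beside the carbonyl | COCOc1cc(CCc2ccc(OCc3ccccc3)c(OC)c2)cc(OC)c1C(=O)c1c(O)cc(OCc2ccccc2)cc1CCc1cccc(OCc2ccccc2)c1 | intermediate
27 | methoxybenzophenone (methyl ether of 26) | COCOc1cc(CCc2ccc(OCc3ccccc3)c(OC)c2)cc(OC)c1C(=O)c1c(OC)cc(OCc2ccccc2)cc1CCc1cccc(OCc2ccccc2)c1 | intermediate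
28 | racemic diaryl carbinol from 27 | COCOc1cc(CCc2ccc(OCc3ccccc3)c(OC)c2)cc(OC)c1C(O)c1c(OC)cc(OCc2ccccc2)cc1CCc1cccc(OCc2ccccc2)c1 | intermediate
29 | 2-{[4-(benzyloxy)-2-{2-[3-(benzyloxy)phenyl]ethyl}-6-methoxyphenyl]methyl}-5-{2-[4-(benzyloxy)-3-methoxyphenyl]ethyl}-1-methoxy-3-(methoxymethoxy)benzene (not isolated) | COCOc1cc(CCc2ccc(OCc3ccccc3)c(OC)c2)cc(OC)c1Cc1c(OC)cc(OCc2ccccc2)cc1CCc1cccc(OCc2ccccc2)c1 | intermediate
30 | 2-{[4-(benzyloxy)-2-{2-[3-(benzyloxy)phenyl]ethyl}-6-methoxyphenyl]methyl}-5-{2-[4-(benzyloxy)-3-methoxyphenyl]ethyl}-3-methoxyphenol | Oc1cc(CCc2ccc(OCc3ccccc3)c(OC)c2)cc(OC)c1Cc1c(OC)cc(OCc2ccccc2)cc1CCc1cccc(OCc2ccccc2)c1 | intermediate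
31 | 4-{2-[3-hydroxy-4-({4-hydroxy-2-[2-(3-hydroxyphenyl)ethyl]-6-methoxyphenyl}methyl)-5-methoxyphenyl]ethyl}-2-methoxyphenol (CNP0078999.0) | COc1cc(CCc2cc(O)c(Cc3c(CCc4cccc(O)c4)cc(O)cc3OC)c(OC)c2)ccc1O | target

Total step count: 16. Longest linear sequence: 11 (steps 1, 2, 3, 5, 6, 7, 12, 13, 14, 15, 16). Compounds 2 and 19 are also catalogue items, and buying them would remove steps 1 and 8.

Steps most likely to fail

(a) Step 12.
- **What may go wrong:** Both carbons that must bond are flanked by two ortho substituents, so addition may be slow. The aryllithium may then act as a base on the benzylic CH2 next to the lactone carbonyl, be consumed by the liberated acetone, or arise together with products of metalation elsewhere (ring A, the OCH2Ph group).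
- **Fallback:** it sets out from 17 and returns at 28, replacing the acyl substitution by addition to a much more reactive formyl group. NaOMe in MeOH opens 17 to the methyl salicylate F1. MeI/K2CO3 then gives its methyl ether F2, LiAlH4 the benzyl alcohol F3 and MnO2 the benzaldehyde F4. Aryllithium 25, made as before, should add to F4 at -78 °C and give carbinol 28 directly, so that steps 13 and 14 fall away.

(b) Step 5.
- **What may go wrong:** Proton exchange between the dianion and the amide may compete, as may reaction through the internal carbon or through oxygen. The sensitive product may also cyclise or decompose early, during the quench and chromatography.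
- **Fallback:** it sets out from 6 and 9 and returns at 14, replacing the hard dianion by soft enolisation of a beta-keto ester. Oxalyl chloride converts 6 into the acid chloride F5. Dienolate 11 is acylated with allyl 3-chloro-3-oxopropanoate to the allyl keto ester F6. MgCl2/pyridine in CH2Cl2 then promotes C-acylation of F6 by F5 to the triacylmethane F7. The zerovalent palladium complex Pd(PPh3)4 with morpholine removes the allyl ester with decarboxylation and should give 14 under nearly neutral conditions.

(c) Step 15.
- **What may go wrong:** The diarylmethyl cation may be intercepted before hydride transfer, either by ring D (seven-membered Friedel-Crafts closure) or by another electron-rich arene. The rings may be alkylated by the methoxymethyl cation, and acid may induce benzyl migration.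
- **Fallback:** it sets out from 27 and returns at 30, avoiding both a free cation and acid in the reduction. HCl in MeOH/THF removes the MOM group to give the ortho-hydroxybenzophenone F8, and ClCO2Et/Et3N gives the aryl ethyl carbonate F9. NaBH4 in aqueous THF reduces the ketone, after which the carbonate shifts to the benzylic oxygen and is expelled. Borohydride then reduces the resulting ortho-quinone methide F10 to 30. Steps 14 and 15 are replaced.

Further compounds
F1 | step 12 | methyl 4-(benzyloxy)-2-{2-[3-(benzyloxy)phenyl]ethyl}-6-hydroxybenzoate | COC(=O)c1c(O)cc(OCc2ccccc2)cc1CCc1cccc(OCc2ccccc2)c1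
F2 | step 12 | methyl 4-(benzyloxy)-2-{2-[3-(benzyloxy)phenyl]ethyl}-6-methoxybenzoate | COC(=O)c1c(OC)cc(OCc2ccccc2)cc1CCc1cccc(OCc2ccccc2)c1
F3 | step 12 | [4-(benzyloxy)-2-{2-[3-(benzyloxy)phenyl]ethyl}-6-methoxyphenyl]methanol | OCc1c(OC)cc(OCc2ccccc2)cc1CCc1cccc(OCc2ccccc2)c1
F4 | step 12 | 4-(benzyloxy)-2-{2-[3-(benzyloxy)phenyl]ethyl}-6-methoxybenzaldehyde | O=Cc1c(OC)cc(OCc2ccccc2)cc1CCc1cccc(OCc2ccccc2)c1
F5 | step 5 | 3-[3-(benzyloxy)phenyl]propanoyl chloride | O=C(Cl)CCc1cccc(OCc2ccccc2)c1
F6 | step 5 | allyl 4-(2,2-dimethyl-4-oxo-4H-1,3-dioxin-6-yl)-3-oxobutanoate | C=CCOC(=O)CC(=O)CC1=CC(=O)OC(C)(C)O1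
F7 | step 5 | allyl 5-[3-(benzyloxy)phenyl]-2-[(2,2-dimethyl-4-oxo-4H-1,3-dioxin-6-yl)acetyl]-3-oxopentanoate | C=CCOC(=O)C(C(=O)CCc1cccc(OCc2ccccc2)c1)C(=O)CC1=CC(=O)OC(C)(C)O1
F8 | step 15 | [4-(benzyloxy)-2-{2-[3-(benzyloxy)phenyl]ethyl}-6-methoxyphenyl][4-{2-[4-(benzyloxy)-3-methoxyphenyl]ethyl}-2-hydroxy-6-methoxyphenyl]methanone | COc1cc(CCc2ccc(OCc3ccccc3)c(OC)c2)cc(O)c1C(=O)c1c(OC)cc(OCc2ccccc2)cc1CCc1cccc(OCc2ccccc2)c1
F9 | step 15 | ethyl carbonate of the ring B phenol of F8 | CCOC(=O)Oc1cc(CCc2ccc(OCc3ccccc3)c(OC)c2)cc(OC)c1C(=O)c1c(OC)cc(OCc2ccccc2)cc1CCc1cccc(OCc2ccccc2)c1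
F10 | step 15 | ring B ortho-quinone methide (transient, exocyclic geometry undefined) | O=C1C=C(CCc2ccc(OCc3ccccc3)c(OC)c2)C=C(OC)C1=Cc1c(OC)cc(OCc2ccccc2)cc1CCc1cccc(OCc2ccccc2)c1
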